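**Plan**
- Retrosynthetic cuts:
  - (a) the ring bond between the vinylic CH of the CH2OH-bearing alkene and its allylic ring CH2;
  - (b) the bond from the fully substituted carbon of that alkene to its other ring CH2;
  - (c) the CH=/CH2 bond and the methyl group of the E methyl alkene;
  - (d) the C=CH2 bond and the homoprenyl–C bond of the side chain;
  - (e) the bond from the stereocentre to the allylic CH2 of the Z alkene.
- Forward, the chain is joined in the order e, d, c, b. No ring exists until step 11, which forms a five-membered oxaborole. Step 13 then makes a 15-membered boracycle and contracts it to the 14-membered carbocycle in one flask.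
- Enabling feature: in HO–CH2–C(=CH–)–CH2 the hydroxyl O and the vinylic CH are 1,4-related, so one boron atom bridges them as a 1,2-oxaborole ring (O, B, CH, C, CH2). Boron is thereby locked cis to CH2O. It masks the OH, accepts the other chain end (a primary CH2–Li) and is expelled as the C–C bond forms.
- Stereochemistry: the R centre comes from an Evans alkylation and the Z alkene from the cis alkene of a six-membered lactone. The E methyl alkene comes from syn carboalumination. The CH2OH alkene comes from the cis-locked oxaborole plus the inversion inherent in iodine-induced 1,2-migration and anti elimination.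

Key step: step 13

Remark: lactone 1 is taken as commercial, and the oxaborolols 24 and 25 are drawn as monomeric B–OH forms although they may partly exist as anhydrides.

**Step 1**
Reactants: 1 4-methyl-5,6-dihydro-2H-pyran-2-one
Product: 2 (2Z)-3-methylpent-2-ene-1,5-diol
Conditions: i-Bu2AlH (4.5 equiv), CH2Cl2, −78 to 0 °C; aq. potassium sodium tartrate
Reagents that add atoms: none
Why: 1,2-Reduction of the unsaturated lactone with an aluminium hydride opens the ring to the diol, and the Z geometry is inherited from the cis ring alkene.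

**Step 2**
Reactants: 2 (2Z)-3-methylpent-2-ene-1,5-diol
Product: 3 (2Z)-1,5-dichloro-3-methylpent-2-ene
Conditions: PPh3, N-chlorosuccinimide (2.4 equiv each), CH2Cl2, 0 °C to rt
Reagents that add atoms: N-chlorosuccinimide O=C1CCC(=O)N1Cl
Why: Appel-type chlorination replaces both primary hydroxyls by SN2 without allylic shift, and fast double activation should keep a hydroxy chloride from closing to a dihydropyran.

**Step 3**
Reactants: 3 (2Z)-1,5-dichloro-3-methylpent-2-ene
Product: 4 (2Z)-1-bromo-5-chloro-3-methylpent-2-ene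
Conditions: LiBr (5 equiv), acetone, rt, dark
Reagents that add atoms: lithium bromide [Li+].[Br-]
Why: Finkelstein-type halide exchange touches only the allylic chloride at room temperature and is driven by the poor solubility of LiCl in acetone, which leaves one reactive and one dormant carbon–halogen bond.

**Step 4**
Reactants: 5 hex-5-ynoic acid; 6 (4S)-4-benzyl-1,3-oxazolidin-2-one
Product: 8 (4S)-4-benzyl-3-(hex-5-ynoyl)-1,3-oxazolidin-2-one, via hex-5-ynoic pivalic anhydride 7 (not isolated)
Conditions: t-BuCOCl, Et3N, THF, −20 °C; then 6, LiCl, rt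
Reagents that add atoms: none
Why: Mixed-anhydride N-acylation of the oxazolidinone under LiCl/Et3N conditions needs no strong base, so the terminal alkyne is untouched.

**Step 5**
Reactants: 8 (4S)-4-benzyl-3-(hex-5-ynoyl)-1,3-oxazolidin-2-one; 4 (2Z)-1-bromo-5-chloro-3-methylpent-2-ene
Product: 10 (4S)-4-benzyl-3-[(2R,4Z)-2-(but-3-yn-1-yl)-7-chloro-5-methylhept-4-enoyl]-1,3-oxazolidin-2-one, via sodium Z-enolate 9 (not isolated)
Conditions: NaN(SiMe3)2 (1.1 equiv), THF, −78 °C; then 4 (1.5 equiv), −78 to −40 °C
Reagents that add atoms: none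
Why: In this Evans asymmetric alkylation the chelated sodium Z-enolate is attacked by the allylic bromide on the face opposite the benzyl group, which sets the R centre, while the alkyl chloride and the alkyne C–H are inert at this temperature.

**Step 6**
Reactants: 10 (4S)-4-benzyl-3-[(2R,4Z)-2-(but-3-yn-1-yl)-7-chloro-5-methylhept-4-enoyl]-1,3-oxazolidin-2-one
Product: 11 (2R,4Z)-2-(but-3-yn-1-yl)-7-chloro-N-methoxy-N,5-dimethylhept-4-enamide
Conditions: MeNH(OMe)·HCl, AlMe3 (3 equiv each), CH2Cl2, 0 °C to rt
Reagents that add atoms: N,O-dimethylhydroxylamine hydrochloride CNOC.Cl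
Why: Aluminium-amide transamination (Weinreb amide synthesis) cleaves the exocyclic acyl–N bond without base, so the α-centre is kept and the auxiliary is recovered.

**Step 7**
Reactants: 11 (2R,4Z)-2-(but-3-yn-1-yl)-7-chloro-N-methoxy-N,5-dimethylhept-4-enamide; 12 5-bromo-2-methylpent-2-ene
Product: 14 (7R,9Z)-7-(but-3-yn-1-yl)-12-chloro-2,10-dimethyldodeca-2,9-dien-6-one, via 4-methylpent-3-enylmagnesium bromide 13 (not isolated)
Conditions: 12, Mg, THF; then 11, THF, 0 °C (2.5 equiv of 13); dilute aq. HCl
Reagents that add atoms: none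
Why: In the Weinreb ketone synthesis the chelated tetrahedral adduct stops the addition at the ketone stage, and the surplus Grignard reagent covers any deprotonation of the alkyne.

**Step 8**
Reactants: 14 (7R,9Z)-7-(but-3-yn-1-yl)-12-chloro-2,10-dimethyldodeca-2,9-dien-6-one
Product: 15 (7R,9Z)-7-(but-3-yn-1-yl)-12-chloro-2,10-dimethyl-6-methylidenedodeca-2,9-diene
Conditions: Zn, CH2Br2, TiCl4 (pre-aged), THF–CH2Cl2, 0 °C to rt
Reagents that add atoms: dibromomethane BrCBr
Why: Takai–Lombardo methylenation is non-basic, so the enolisable α-stereocentre should not epimerise, and unlike titanocene methylidene reagents it leaves the terminal alkyne alone.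

**Step 9**
Reactants: 15 (7R,9Z)-7-(but-3-yn-1-yl)-12-chloro-2,10-dimethyl-6-methylidenedodeca-2,9-diene
Product: 18 (3E,7R,9Z)-12-chloro-4,10-dimethyl-7-(6-methylhepta-1,5-dien-2-yl)dodeca-3,9-dien-1-ol, via E-alkenyldimethylalane 16 (not isolated), via lithium butyl alanate 17 (not isolated)
Conditions: AlMe3, Cp2ZrCl2 (cat.), CH2Cl2, rt; evaporate; n-BuLi, hexane–THF, 0 °C; oxirane, −30 °C to rt; H2O
Reagents that add atoms: trimethylaluminium C[Al](C)C; oxirane C1CO1
Why: Negishi zirconium-catalysed carboalumination adds methyl (internal carbon) and aluminium (terminal carbon) syn to the alkyne only, and the derived alanate opens oxirane with retention, which fixes the E trisubstituted alkene.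

**Step 10**
Reactants: 18 (3E,7R,9Z)-12-chloro-4,10-dimethyl-7-(6-methylhepta-1,5-dien-2-yl)dodeca-3,9-dien-1-ol
Product: 19 (3E,7R,9Z)-1-bromo-12-chloro-4,10-dimethyl-7-(6-methylhepta-1,5-dien-2-yl)dodeca-3,9-diene
Conditions: CBr4, PPh3, CH2Cl2, 0 °C
Reagents that add atoms: tetrabromomethane BrC(Br)(Br)Br
Why: The Appel reaction converts the primary homoallylic alcohol to the bromide under neutral conditions that leave the four alkenes and the chloride unchanged.

**Step 11**
Reactants: 19 (3E,7R,9Z)-1-bromo-12-chloro-4,10-dimethyl-7-(6-methylhepta-1,5-dien-2-yl)dodeca-3,9-diene; 20 prop-2-yn-1-ol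
Product: 24 4-[(3E,7R,9Z)-12-chloro-4,10-dimethyl-7-(6-methylhepta-1,5-dien-2-yl)dodeca-3,9-dien-1-yl]-1,2-oxaborol-2(5H)-ol, via homoallylic Grignard reagent 21 (not isolated), via chloromagnesium propargyl alkoxide 22 (not isolated), via chelated alkenylmagnesium 23 (not isolated)
Conditions: 19, Mg, THF, rt; separately 20, i-PrMgCl (1.0 equiv), THF, 0 °C; combine, CuI (20 mol %), rt; B(OMe)3, −78 °C to rt; dilute aq. HCl
Reagents that add atoms: trimethyl borate COB(OC)OC; water O
Why: Magnesium inserts into C–Br and not C–Cl, copper-catalysed anti-carbomagnesiation of the propargylic alkoxide puts the alkyl group on the internal carbon and magnesium on the terminal carbon cis to CH2O (five-membered chelate), and borylation of this alkenyl Grignard reagent followed by hydrolysis closes the oxaborole.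

**Step 12**
Reactants: 24 4-[(3E,7R,9Z)-12-chloro-4,10-dimethyl-7-(6-methylhepta-1,5-dien-2-yl)dodeca-3,9-dien-1-yl]-1,2-oxaborol-2(5H)-ol
Product: 25 4-[(3E,7R,9Z)-12-iodo-4,10-dimethyl-7-(6-methylhepta-1,5-dien-2-yl)dodeca-3,9-dien-1-yl]-1,2-oxaborol-2(5H)-ol
Conditions: NaI (10 equiv), 2-butanone, 80 °C
Reagents that add atoms: sodium iodide [Na+].[I-]
Why: The Finkelstein reaction wakes the dormant primary chloride as the iodide needed for fast halogen–lithium exchange, and the cyclic alkenylboronic hemiester is inert to iodide.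

**Step 13**
Reactants: 25 4-[(3E,7R,9Z)-12-iodo-4,10-dimethyl-7-(6-methylhepta-1,5-dien-2-yl)dodeca-3,9-dien-1-yl]-1,2-oxaborol-2(5H)-ol
Product: 30 [(1E,5Z,8R,11E)-5,11-dimethyl-8-(6-methylhepta-1,5-dien-2-yl)cyclotetradeca-1,5,11-trien-1-yl]methanol (target), via B-methoxy oxaborole 26 (not isolated), via primary alkyllithium 27 (not isolated), via bicyclic lithium boronate 28 (not isolated), via iodo-oxaborolane 29 (not isolated)
Conditions: MeOH–toluene, evaporate (3 times); 26 and t-BuLi (2.1 equiv) added in parallel over 4 h to Et2O–pentane, −78 °C; I2, THF, −78 °C; NaOMe, MeOH, −78 °C to rt; aq. Na2S2O3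
Reagents that add atoms: none
Why: Proposed new method: iodine–lithium exchange at the primary iodide should outrun attack of t-BuLi on boron, and under pseudo-high dilution the CH2–Li end adds to the trigonal boron of its own oxaborole to give boronate 28, in which boron is one member of a 15-membered ring. Iodine then attacks the electron-rich B–CH=C bond, the CH2 group migrates from boron to the vinylic CH carbon anti to the iodonium (1,2-metallate shift), and this ring contraction closes the 14-membered carbocycle as the cis-fused iodo-oxaborolane 29. NaOMe exchanges at boron and triggers anti elimination of boron and iodide, so the geometry of the alkenyl–boron bond is inverted and the borate ester of the product is cleaved by methanol. Because boron can sit only cis to CH2O in the five-membered ring, the migrated CH2 must end trans to CH2OH, which is the E alkene of the target; attack on the two alkene faces gives two diastereomers of 29 that converge on one product, no new stereocentre survives, and the R centre is untouched. The closest known reaction types are the Zweifel olefination of alkenylboronic esters with alkyllithiums and the electrophile-induced ring contraction of five- and six-membered cyclic alkenyl boronate complexes made by halogen–lithium exchange beside a boronic ester, the ring size being the new element. The step needs cyclisation to beat oligomerisation (slow parallel addition, three chain alkenes that restrict the chain, inert boronate once formed) and iodine to pick the boronate alkene over the four other C=C bonds (its far higher nucleophilicity).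

**Compound list**
1 | 4-methyl-5,6-dihydro-2H-pyran-2-one | CC1=CC(=O)OCC1 | starting material
2 | (2Z)-3-methylpent-2-ene-1,5-diol | OC/C=C(/C)CCO | intermediate
3 | (2Z)-1,5-dichloro-3-methylpent-2-ene | ClC/C=C(/C)CCCl | intermediate
4 | (2Z)-1-bromo-5-chloro-3-methylpent-2-ene | BrC/C=C(/C)CCCl | intermediate
5 | hex-5-ynoic acid | C#CCCCC(=O)O | starting material
6 | (4S)-4-benzyl-1,3-oxazolidin-2-one | O=C1OC[C@H](Cc2ccccc2)N1 | starting material
7 | hex-5-ynoic pivalic anhydride | C#CCCCC(=O)OC(=O)C(C)(C)C | intermediate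
8 | (4S)-4-benzyl-3-(hex-5-ynoyl)-1,3-oxazolidin-2-one | O=C1OC[C@H](Cc2ccccc2)N1C(=O)CCCC#C | intermediate
9 | sodium Z-enolate of 8 | [Na+].[O-]/C(=C\CCC#C)N1[C@@H](Cc2ccccc2)COC1=O | intermediate
10 | (4S)-4-benzyl-3-[(2R,4Z)-2-(but-3-yn-1-yl)-7-chloro-5-methylhept-4-enoyl]-1,3-oxazolidin-2-one | O=C1OC[C@H](Cc2ccccc2)N1C(=O)[C@@H](C/C=C(/C)CCCl)CCC#C | intermediate
11 | (2R,4Z)-2-(but-3-yn-1-yl)-7-chloro-N-methoxy-N,5-dimethylhept-4-enamide | CON(C)C(=O)[C@@H](C/C=C(/C)CCCl)CCC#C | intermediate
12 | 5-bromo-2-methylpent-2-ene | CC(C)=CCCBr | starting material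
13 | 4-methylpent-3-enylmagnesium bromide | CC(C)=CCC[Mg]Br | intermediate
14 | (7R,9Z)-7-(but-3-yn-1-yl)-12-chloro-2,10-dimethyldodeca-2,9-dien-6-one | CC(C)=CCCC(=O)[C@@H](C/C=C(/C)CCCl)CCC#C | intermediate
15 | (7R,9Z)-7-(but-3-yn-1-yl)-12-chloro-2,10-dimethyl-6-methylidenedodeca-2,9-diene | C=C(CCC=C(C)C)[C@@H](C/C=C(/C)CCCl)CCC#C | intermediate
16 | E-alkenyldimethylalane from 15 (Me and Al syn) | C=C(CCC=C(C)C)[C@@H](C/C=C(/C)CCCl)CC/C(C)=C/[Al](C)C | intermediate
17 | lithium butyl(dimethyl)alkenylalanate from 16 | [Li+].C=C(CCC=C(C)C)[C@@H](C/C=C(/C)CCCl)CC/C(C)=C/[Al-](C)(C)CCCC | intermediate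
18 | (3E,7R,9Z)-12-chloro-4,10-dimethyl-7-(6-methylhepta-1,5-dien-2-yl)dodeca-3,9-dien-1-ol | C=C(CCC=C(C)C)[C@@H](C/C=C(/C)CCCl)CC/C(C)=C/CCO | intermediate
19 | (3E,7R,9Z)-1-bromo-12-chloro-4,10-dimethyl-7-(6-methylhepta-1,5-dien-2-yl)dodeca-3,9-diene | C=C(CCC=C(C)C)[C@@H](C/C=C(/C)CCCl)CC/C(C)=C/CCBr | intermediate
20 | prop-2-yn-1-ol | C#CCO | starting material
21 | Grignard reagent of 19 | C=C(CCC=C(C)C)[C@@H](C/C=C(/C)CCCl)CC/C(C)=C/CC[Mg]Br | intermediate
22 | chloromagnesium prop-2-yn-1-olate | C#CCO[Mg]Cl | intermediate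
23 | alkenylmagnesium adduct (Mg cis to CH2O) | C=C(CCC=C(C)C)[C@@H](C/C=C(/C)CCCl)CC/C(C)=C/CC/C(CO[Mg]Cl)=C/[Mg]Br | intermediate
24 | 4-[(3E,7R,9Z)-12-chloro-4,10-dimethyl-7-(6-methylhepta-1,5-dien-2-yl)dodeca-3,9-dien-1-yl]-1,2-oxaborol-2(5H)-ol | C=C(CCC=C(C)C)[C@@H](C/C=C(/C)CCCl)CC/C(C)=C/CCC1=CB(O)OC1 | intermediate
25 | 12-iodo analogue of 24 | C=C(CCC=C(C)C)[C@@H](C/C=C(/C)CCI)CC/C(C)=C/CCC1=CB(O)OC1 | intermediate
26 | 2-methoxy-2,5-dihydro-1,2-oxaborole from 25 | C=C(CCC=C(C)C)[C@@H](C/C=C(/C)CCI)CC/C(C)=C/CCC1=CB(OC)OC1 | intermediate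
27 | primary alkyllithium from 26 | C=C(CCC=C(C)C)[C@@H](C/C=C(/C)CC[Li])CC/C(C)=C/CCC1=CB(OC)OC1 | intermediate
28 | bicyclic lithium boronate (boron in the oxaborole and in a 15-membered ring; configuration at boron open) | [Li+].C=C(CCC=C(C)C)[C@H]1C/C=C(/C)CC[B-]2(OC)OCC(=C2)CC/C=C(\C)CC1 | intermediate
29 | cis-fused iodo-oxaborolane on the 14-membered ring (one of two diastereomers shown; the other has both new centres inverted) | C=C(CCC=C(C)C)[C@H]1C/C=C(/C)CC[C@H]2B(OC)OC[C@@]2(I)CC/C=C(\C)CC1 | intermediate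
30 | [(1E,5Z,8R,11E)-5,11-dimethyl-8-(6-methylhepta-1,5-dien-2-yl)cyclotetradeca-1,5,11-trien-1-yl]methanol | C=C(CCC=C(C)C)[C@H]1C/C=C(/C)CC/C=C(/CO)CC/C=C(\C)CC1 | target

**Counts**
Total step count: 13. Longest linear sequence: 12 steps (steps 1–3 and 5–13).

**Steps most likely to fail**

1. Step 13 (Proposed new method).
   - What may go wrong: chain growth between molecules instead of ring closure, or addition of t-BuLi to boron before the iodine–lithium exchange.
   - The fallback sets out from 25, comes back at 30 and uses known chemistry only.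
   - Iododeboronation with retention (NaOH, I2, THF–H2O, 0 °C) should give the Z iodoalkenol bearing the primary iodide F1.
   - Iodine–zinc exchange at the primary iodide with Et2Zn (cat. CuI), which also masks the hydroxyl as its ethylzinc alkoxide, gives the organozinc species F2.
   - Slow addition of F2 to PdCl2(dppf) in THF closes the same bond by an intramolecular Negishi coupling with retention. This gives the 1Z isomer of the target F3, in which the ring CH2 is cis to CH2OH.
   - MnO2 gives the Z enal F4.
   - Reversible conjugate addition of a catalytic nucleophile (PhSH, Et3N, CH2Cl2) should equilibrate it to the more stable E enal F5.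
   - Luche reduction (NaBH4, CeCl3·7H2O, MeOH) gives 30.

2. Step 11.
   - What may go wrong: the advanced Grignard reagent cannot be used in excess, so slow carbomagnesiation and protonation of the organomagnesium species by the acetylenic C–H may compete.
   - The fallback sets out from 19, comes back at 24 and replaces carbometallation by enolate chemistry.
   - Alkylation of the lithium enolate of tert-butyl acetate (LiN(i-Pr)2, THF–DMPU) with 19 should give the tert-butyl ester F6.
   - Formylation (LiN(i-Pr)2, HCO2Et) gives the α-formyl ester F7.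
   - Z-selective enol tosylation (TsCl, N-methylimidazole, LiOH) gives the enol tosylate F8, with OTs cis to the ester.
   - Miyaura borylation (B2pin2, PdCl2(dppf), KOPh, toluene) gives the Z β-boryl acrylate F9.
   - Reduction with i-Bu2AlH and an acidic aqueous work-up closes the oxaborole and gives 24.

3. Step 8.
   - What may go wrong: sluggish methylenation of the hindered ketone, and loss of configuration at the α-carbon through metal enolates.
   - The fallback sets out from 11, comes back at 15 and makes the 1,1-disubstituted alkene by cross-coupling.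
   - MeMgBr converts 11 into the methyl ketone F10.
   - Kinetic deprotonation at the methyl group and triflation (KN(SiMe3)2, PhNTf2, THF, −78 °C) give the 2-triflyloxy-1-alkene F11.
   - A Kumada-type coupling with 13 catalysed by Fe(acac)3 (THF, −30 °C) gives 15.

**Further compounds**
F1 | step 13 | (2Z)-3-iodo-2-[(3E,7R,9Z)-12-iodo-4,10-dimethyl-7-(6-methylhepta-1,5-dien-2-yl)dodeca-3,9-dien-1-yl]prop-2-en-1-ol | C=C(CCC=C(C)C)[C@@H](C/C=C(/C)CCI)CC/C(C)=C/CC/C(CO)=C/I
F2 | step 13 | alkyl(ethyl)zinc and ethylzinc alkoxide derived from F1 | C=C(CCC=C(C)C)[C@@H](C/C=C(/C)CC[Zn]CC)CC/C(C)=C/CC/C(CO[Zn]CC)=C/I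
F3 | step 13 | [(1Z,5Z,8R,11E)-5,11-dimethyl-8-(6-methylhepta-1,5-dien-2-yl)cyclotetradeca-1,5,11-trien-1-yl]methanol | C=C(CCC=C(C)C)[C@H]1C/C=C(/C)CC/C=C(\CO)CC/C=C(\C)CC1
F4 | step 13 | (1Z,5Z,8R,11E)-5,11-dimethyl-8-(6-methylhepta-1,5-dien-2-yl)cyclotetradeca-1,5,11-triene-1-carbaldehyde | C=C(CCC=C(C)C)[C@H]1C/C=C(/C)CC/C=C(\C=O)CC/C=C(\C)CC1
F5 | step 13 | (1E,5Z,8R,11E)-5,11-dimethyl-8-(6-methylhepta-1,5-dien-2-yl)cyclotetradeca-1,5,11-triene-1-carbaldehyde | C=C(CCC=C(C)C)[C@H]1C/C=C(/C)CC/C=C(/C=O)CC/C=C(\C)CC1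
F6 | step 11 | tert-butyl (5E,9R,11Z)-14-chloro-6,12-dimethyl-9-(6-methylhepta-1,5-dien-2-yl)tetradeca-5,11-dienoate | C=C(CCC=C(C)C)[C@@H](C/C=C(/C)CCCl)CC/C(C)=C/CCCC(=O)OC(C)(C)C
F7 | step 11 | 2-formyl derivative of F6 (C2 not defined, enolisable) | C=C(CCC=C(C)C)[C@@H](C/C=C(/C)CCCl)CC/C(C)=C/CCC(C=O)C(=O)OC(C)(C)C
F8 | step 11 | Z enol tosylate of F7 (OTs cis to the ester) | C=C(CCC=C(C)C)[C@@H](C/C=C(/C)CCCl)CC/C(C)=C/CC/C(C(=O)OC(C)(C)C)=C/OS(=O)(=O)c1ccc(C)cc1
F9 | step 11 | Z β-(pinacolboryl)acrylate from F8 (boron cis to the ester) | C=C(CCC=C(C)C)[C@@H](C/C=C(/C)CCCl)CC/C(C)=C/CC/C(C(=O)OC(C)(C)C)=C/B1OC(C)(C)C(C)(C)O1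
F10 | step 8 | (3R,5Z)-3-(but-3-yn-1-yl)-8-chloro-6-methyloct-5-en-2-one | CC(=O)[C@@H](C/C=C(/C)CCCl)CCC#C
F11 | step 8 | (3R,5Z)-3-(but-3-yn-1-yl)-8-chloro-6-methylocta-1,5-dien-2-yl trifluoromethanesulfonate | C=C(OS(=O)(=O)C(F)(F)F)[C@@H](C/C=C(/C)CCCl)CCC#C
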